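**Phlorofucofuroeckol A (27): synthesis plan built on a sigmatropic benzofuran synthesis with phloroglucinol as the ketone**

Atom labels: rings B and C carry dibenzofuran numbers (ring B: C1–C4, C4a, C9b; ring C: C5a, C6–C9, C9a). Ring A carbons are A1 (ring E ether), A2 (OH), A3 (H), A4 (OH), A5 and A6 (dioxin; A5 is bonded through oxygen to C1, A6 to C2).

## The problem

Phlorofucofuroeckol A (27) consists of five phloroglucinol-derived benzene rings. Rings B and C share a furan, rings A and B share a 1,4-dioxin, and rings E and D are attached to rings A and C by diaryl ether bonds. There is no stereocentre, so every difficulty is one of regiochemistry and crowding. The hardest bond is the biaryl bond C9a–C9b, which has an oxygen-bearing carbon on all four ortho positions (C1, C4a, C5a, C9) and is a poor candidate for cross-coupling. The second problem is the dioxin: the oxygens on C1 and C2 must be joined to A5 and A6 of an unsymmetrical ring A in one sense only. The nine free hydroxyls make 27 an oxidation-prone polyphenol, so they stay etherified until the last step. Several intermediates are sensitive as well: an O-arylhydroxylamine with a weak N–O bond, a quinone and a hydroquinone. The structure offers one simplification: C4a of ring B and the two carbons meta to it (C1, C3) all carry oxygen, so ring B without its C2 oxygen is phloroglucinol, whose three ring CH carbons are equivalent and whose keto tautomer can act as a cyclic 1,3-diketone. On ring C, the furan-oxygen carbon C5a has only one unoccupied ortho position (the future C9a), because C6 carries the ring D ether.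

## Retrosynthesis

**27 from 26.** The last cut removes nine O–alkyl bonds (seven methyl, two isopropyl). Alkyl ethers are chosen because they survive the acid of the key step, carbonate bases, CuI catalysis and peracid. Isopropyl marks the two oxygens that had to be told apart from a neighbour and falls with the methyl groups under BBr3. Benzyl is avoided at this stage because benzyl cations would alkylate the electron-rich rings. The forward step must cleave all nine ethers without touching the diaryl ether, furan or dioxin bonds.

**26 from 25.** The dioxin bond between the C2 oxygen and A6 is cut, leading to bromophenol 25, which closes by an intramolecular CuI-catalysed etherification. The shorter neighbour would be a one-pot double displacement on quinone 18 by a ring B catechol (F6 in the fallback to step 15). That was set aside as the main line because two oxygens meet two different quinone carbons. In addition, the first-formed aryloxyquinone carbon is a vinylogous ester that the neighbouring phenoxide can attack, shifting ring A from one oxygen to the other, so the sense of annulation is not secured. In 25, ring A is an electron-rich arene where such a shift cannot occur and only one six-membered ring can form.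

**25 from 23.** The C2 oxygen is traced back to a formyl group (Baeyer–Villiger oxidation). As carbon, C2 cannot compete with the C1 oxygen for ring A while ring A is still a quinone. This fixes the order in which the two dioxin bonds are made.

**23 from 21 and 22; 21 from 20.** The ring E ether bond at the A1 oxygen is cut to give phenol 21 and iodide 22 (CuI-catalysed arylation). Before that, the A4 hydroxyl of hydroquinone 20 is capped as its isopropyl ether. The forward steps rely on the A4 hydroxyl having a free ortho position while the A1 hydroxyl sits between bromine and methoxyl, and on the aryl iodide reacting before the hindered aryl bromide of 21.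

**20 from 14 and 18.** The first dioxin bond (C1 oxygen to A5) is cut. Ring A enters as dibromoquinone 18, the only form in which a pentaoxygenated ring is electrophilic enough to take the crowded bay phenoxide of 14 at room temperature. With a single nucleophilic oxygen present, regiochemistry depends only on the quinone: attack is expected para to its methoxyl, which is A5. Reduction then removes the quinone reactivity.

**18 from 16 from 15.** Quinone 18 comes from 5-bromovanillin (15) by a second bromination and Dakin oxidation/oxidation. The vanillin substitution pattern already holds the methoxyl, the two oxygens and the hydrogen of ring A in the right places.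

**14 from 13 from 12.** The formyl group is removed (ortho-formylation of the bay phenol, whose only ortho CH is C2) and the isopropyl group on the C3 oxygen is removed. The forward protection must distinguish the unhindered 3-hydroxyl of diol 12 from the bay 1-hydroxyl.

**12 from 8 and 9.** This is the key cut: the biaryl bond C9a–C9b and the furan bond O–C4a, leading to O-arylhydroxylamine 8 and phloroglucinol (9). Against a cross-coupling of two fully ortho-substituted partners, this forms the hindered C–C bond intramolecularly through a six-membered transition state and needs no halogen or metal on either ring. The precursor pair is one commodity chemical and one diaryl ether.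

**8 from 7; 7 from 6; 6 from 4 and 5; 4 from 2 from 1.** The N–O bond is cut (electrophilic amination of phenol 7), then the ring D ether (CuI-catalysed coupling of phenol 4 with bromide 5). Phenol 4 comes from salicylaldehyde 1, whose existing hydroxyl is benzylated and whose formyl group becomes the ring D oxygen by Baeyer–Villiger oxidation. A route through a symmetrical trimethyl ether would be one step shorter but would end in the selective cleavage of one methoxyl out of five; the benzyl group decides that question at the start.

## Roads not taken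

**Alternative 1:** Ring A enters as a dichloroquinone at the very start. Both dioxin C–O bonds are cut between catechol aldehyde A1 (3,4-dihydroxy-5-methoxybenzaldehyde, the future ring B) and 2,3-dichloro-5-methoxy-1,4-benzoquinone A2. In the forward step the dianion of A1 displaces both vinylic chlorides and closes the dioxin, giving quinone aldehyde A3.
- Merits: two cheap components, the dioxin made in the first step, and a formyl group para to the central catechol oxygen. That oxygen is much the less basic, so which oxygen ends on which quinone carbon is biased by the substrate. In this respect the alternative is better than the present plan, which spends three steps (formyl mask in step 8, reduction in step 11, CuI closure in step 15) to fix the same connectivity.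
- Weak points: after A3 the aldehyde must become the phenol that ends as the furan oxygen, and the dibenzofuran must then be built on a ring B that is no longer symmetric. Its two ortho CH carbons differ, so the biaryl bond faces a regiochemical choice at the most hindered position of the molecule. The two hydroquinone oxygens of ring A also still have to be told apart.
- Comparison: the alternative solves the easier problem (dioxin) early and leaves the harder one (biaryl and furan) without the symmetry that the present plan uses.

**Alternative 2:** Ring A is built by ring expansion of a four-membered ring. The racemic cyclobutenone A4 carries the ring E aryloxy group, an isopropoxy group, a silyloxy group and a 1-ethoxyvinyl group. On heating it opens to a vinylketene that closes to phenol A5, in which ring E is attached and all five ring A oxygens carry different groups.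
- Merits: complete differentiation of ring A, and a ring E ether made on a cyclobutenedione ester instead of a hindered phenol. In both respects it is better than the present plan, which needs a selective hydroquinone alkylation (step 12) and a hindered CuI arylation (step 13).
- Weak points: the carbonyl addition that makes A4 must choose between two similar vinylogous ester carbonyls. A5 then has to be joined to ring B through two ring A oxygens, which asks ring B to be a 1,2-dielectrophile, and an electron-rich phloroglucinol ring is not one. The dibenzofuran is not addressed, and four kinds of protecting group must be handled.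
- Comparison: the present plan sets against it a ring A that comes in two steps from 5-bromovanillin and enters as an electrophile, which matches the nucleophilic oxygens that ring B naturally offers.

**Alternative 3:** Both terminal rings are grown from alkynyl ethers. Rings D and E are cut together, back to the core bis(ethynyl ether) A6 and two molecules of 3-ethoxycyclobut-2-en-1-one A7. Each benzannulation joins the ketene carbon to the alkyne CH and gives a 3-ethoxy-5-hydroxyphenyl ether, so A8 is the target skeleton as a pentamethyl diethyl ether with two free phenols.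
- Merits: two rings in one two-directional step and no diaryl ether coupling at all, since both ether oxygens are already on the core. Here it is better than the present plan, which needs two CuI arylations of doubly ortho-substituted phenols (steps 3 and 13).
- Weak points: A6 contains the whole B–A–C core, so the dibenzofuran and the dioxin are only moved into the synthesis of A6. Aryl ethynyl ethers on electron-rich rings are labile and must be carried through heating. Two kinds of alkyl ether remain to be cleaved.
- Comparison: this is an endgame and not a plan for the core. The present plan sets against it commercial aryl halides for rings D and E and a solution for the biaryl bond.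

Key step: step 6

Remark: ring A is brought in as the dibromoquinone 18 because it is two steps from 5-bromovanillin; vinylic bromide should be displaced from a quinone in the same way as chloride.
Remark: O-(mesitylsulfonyl)hydroxylamine (MSH) is prepared immediately before use from commercial ethyl O-(mesitylsulfonyl)acetohydroximate and is treated as a reagent.

## Steps

Step 1
Reactants: 1 2-hydroxy-4,6-dimethoxybenzaldehyde
Product: 2 2-(benzyloxy)-4,6-dimethoxybenzaldehyde
Conditions: BnBr, K2CO3, DMF, rt
Reagents that add atoms: benzyl bromide, BrCc1ccccc1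
Why: Williamson etherification of the phenol; the benzyl group marks the oxygen that will later carry nitrogen and can be removed by hydrogenolysis without touching methyl ethers.

Step 2
Reactants: 2 2-(benzyloxy)-4,6-dimethoxybenzaldehyde
Product: 4 2-(benzyloxy)-4,6-dimethoxyphenol, via aryl formate 3 (not isolated)
Conditions: mCPBA, CH2Cl2, 0 °C to rt; then K2CO3 (0.2 equiv), MeOH, rt
Reagents that add atoms: mCPBA, O=C(OO)c1cccc(Cl)c1
Why: Baeyer–Villiger oxidation of a 2,4,6-trialkoxybenzaldehyde, in which the electron-rich aryl group migrates; methanolysis of the formate frees the phenol that will carry ring D.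

Step 3
Reactants: 4 2-(benzyloxy)-4,6-dimethoxyphenol, 5 1-bromo-3,5-dimethoxybenzene
Product: 6 1-(benzyloxy)-2-(3,5-dimethoxyphenoxy)-3,5-dimethoxybenzene
Conditions: CuI (10 mol%), picolinic acid (20 mol%), K3PO4, DMSO, 90 °C, argon
Reagents that add atoms: none
Why: Ullmann diaryl ether synthesis under the picolinic acid conditions developed for 2,6-disubstituted phenols; the aryl bromide has no ortho substituent.

Step 4
Reactants: 6 1-(benzyloxy)-2-(3,5-dimethoxyphenoxy)-3,5-dimethoxybenzene
Product: 7 2-(3,5-dimethoxyphenoxy)-3,5-dimethoxyphenol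
Conditions: H2 (1 atm), Pd/C, EtOAc/EtOH, rt
Reagents that add atoms: none
Why: Hydrogenolysis of a benzyl aryl ether; methyl ethers and the diaryl ether are inert, so only the oxygen meant for nitrogen is freed.

Step 5
Reactants: 7 2-(3,5-dimethoxyphenoxy)-3,5-dimethoxyphenol
Product: 8 O-[2-(3,5-dimethoxyphenoxy)-3,5-dimethoxyphenyl]hydroxylamine
Conditions: NaH, DMF, 0 °C; then MSH, 0 °C to rt; used without delay
Reagents that add atoms: O-(mesitylsulfonyl)hydroxylamine (MSH), Cc1cc(C)c(S(=O)(=O)ON)c(C)c1
Why: Electrophilic amination of a phenoxide on oxygen by a sulfonyloxyamine, the established route to O-arylhydroxylamines for benzofuran synthesis.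

Step 6
Reactants: 8 O-[2-(3,5-dimethoxyphenoxy)-3,5-dimethoxyphenyl]hydroxylamine, 9 phloroglucinol (benzene-1,3,5-triol)
Product: 12 6-(3,5-dimethoxyphenoxy)-7,9-dimethoxydibenzo[b,d]furan-1,3-diol, via N-aryloxyaniline 10 (not isolated), via aminobiaryl 11 (not isolated)
Conditions: 9 (2 equiv), MsOH (2 equiv), THF, 60 °C, argon
Reagents that add atoms: none
Why: Proposed new method: the closest known reactions are the acid-mediated benzofuran synthesis from O-arylhydroxylamines and ketones or cyclic 1,3-diones (the oxygen counterpart of the Fischer indole synthesis) and the [3,3] shift of N,O-diarylhydroxylamines to 2-amino-2'-hydroxybiaryls; what is new is a triphenol as the carbonyl partner. Acid protonates 9 on carbon, and the keto tautomer condenses with the nitrogen of 8 as a cyclic 1,3-diketone would, giving after loss of water an N-aryloxy enaminone that is the tautomer of N,O-diarylhydroxylamine 10. A [3,3] sigmatropic shift through a six-membered transition state (C6 and C1 of ring C, O, N, and the C–N carbon and an ortho CH of the phloroglucinol ring) breaks the weak N–O bond and forms the tetra-ortho-substituted biaryl bond intramolecularly; tautomerisation gives aminobiaryl 11. The 3,5-dihydroxyaniline ring of 11 is protonated on carbon as readily as 9, and the freed ring C phenol adds to the resulting iminium carbon in a 5-exo-trig closure; loss of ammonia and rearomatisation give the furan of 12. No stereocentre is formed. Regiochemistry is needed on both rings and is fixed by the substrates: the three ring CH carbons of 9 are equivalent, and on ring C the ortho carbon C2 carries the ring D ether, so a shift to it cannot rearomatise and only C6 leads on. A second condensation is limited because 12 is a resorcinol, much less ketone-like than 9, which is used in excess.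

Step 7
Reactants: 12 6-(3,5-dimethoxyphenoxy)-7,9-dimethoxydibenzo[b,d]furan-1,3-diol
Product: 13 6-(3,5-dimethoxyphenoxy)-7,9-dimethoxy-3-(propan-2-yloxy)dibenzo[b,d]furan-1-ol
Conditions: 2-bromopropane (1.1 equiv), K2CO3 (1.1 equiv), DMF, 40 °C
Reagents that add atoms: 2-bromopropane, CC(C)Br
Why: Phenoxide alkylation with a secondary bromide is sensitive to crowding: the 3-hydroxyl has two free ortho positions, while the 1-hydroxyl lies in the bay next to the ring junction and can hydrogen-bond to the 9-methoxyl oxygen, so one equivalent should go to O3.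

Step 8
Reactants: 13 6-(3,5-dimethoxyphenoxy)-7,9-dimethoxy-3-(propan-2-yloxy)dibenzo[b,d]furan-1-ol
Product: 14 6-(3,5-dimethoxyphenoxy)-1-hydroxy-7,9-dimethoxy-3-(propan-2-yloxy)dibenzo[b,d]furan-2-carbaldehyde
Conditions: MgCl2, Et3N, (CH2O)n, MeCN, reflux; aq. HCl work-up
Reagents that add atoms: paraformaldehyde (as formaldehyde), C=O
Why: MgCl2-mediated ortho-formylation of phenols (Casnati–Skattebøl) delivers formaldehyde within the magnesium phenoxide to an ortho carbon only, and the bay phenol has a single ortho CH (C2). The aldehyde is the masked C2 oxygen.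

Step 9
Reactants: 15 3-bromo-4-hydroxy-5-methoxybenzaldehyde (5-bromovanillin)
Product: 16 2,3-dibromo-4-hydroxy-5-methoxybenzaldehyde
Conditions: Br2, Fe (cat.), AcOH, 60 °C
Reagents that add atoms: bromine, BrBr
Why: Electrophilic aromatic bromination; of the two free positions the one para to the methoxyl is attacked, which places the second bromine next to the first.

Step 10
Reactants: 16 2,3-dibromo-4-hydroxy-5-methoxybenzaldehyde
Product: 18 2,3-dibromo-5-methoxycyclohexa-2,5-diene-1,4-dione, via hydroquinone 17 (not isolated)
Conditions: H2O2, NaOH, H2O/THF, 0 °C, N2; then HCl; then FeCl3, H2O, rt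
Reagents that add atoms: hydrogen peroxide, OO
Why: Dakin oxidation of a p-hydroxybenzaldehyde gives the hydroquinone, which FeCl3 oxidises to the quinone; the two bromines become vinylic leaving groups flanked by the quinone carbonyls.

Step 11
Reactants: 14 6-(3,5-dimethoxyphenoxy)-1-hydroxy-7,9-dimethoxy-3-(propan-2-yloxy)dibenzo[b,d]furan-2-carbaldehyde, 18 2,3-dibromo-5-methoxycyclohexa-2,5-diene-1,4-dione
Product: 20 1-(2-bromo-3,6-dihydroxy-4-methoxyphenoxy)-6-(3,5-dimethoxyphenoxy)-7,9-dimethoxy-3-(propan-2-yloxy)dibenzo[b,d]furan-2-carbaldehyde, via aryloxyquinone 19 (not isolated)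
Conditions: Cs2CO3, MeCN, rt; then 18 (1.3 equiv), 0 °C to rt; then Na2S2O4, H2O/EtOAc, rt
Reagents that add atoms: none
Why: Addition–elimination of a phenoxide on a 2,3-dihalo-1,4-quinone; with only one nucleophilic oxygen a single ether forms, and attack is expected at the bromine-bearing carbon para to the methoxyl (A5), because the charge is then taken up by the carbonyl that is not deactivated as a vinylogous ester, as in additions to 2-methoxy-1,4-benzoquinone. Dithionite then reduces the quinone so that ring A becomes an electron-rich arene on which the new ether can no longer be displaced; the position of the ether is to be confirmed by HMBC.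

Step 12
Reactants: 20 1-(2-bromo-3,6-dihydroxy-4-methoxyphenoxy)-6-(3,5-dimethoxyphenoxy)-7,9-dimethoxy-3-(propan-2-yloxy)dibenzo[b,d]furan-2-carbaldehyde
Product: 21 1-[2-bromo-3-hydroxy-4-methoxy-6-(propan-2-yloxy)phenoxy]-6-(3,5-dimethoxyphenoxy)-7,9-dimethoxy-3-(propan-2-yloxy)dibenzo[b,d]furan-2-carbaldehyde
Conditions: 2-bromopropane, K2CO3, DMF, 40 °C, argon
Reagents that add atoms: 2-bromopropane, CC(C)Br
Why: Selective alkylation of the less hindered hydroquinone oxygen: the A4 hydroxyl has a free ortho position, while the A1 hydroxyl lies between bromine and methoxyl, as in the 4-O-alkylation of 2,6-disubstituted hydroquinones.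

Step 13
Reactants: 21 1-[2-bromo-3-hydroxy-4-methoxy-6-(propan-2-yloxy)phenoxy]-6-(3,5-dimethoxyphenoxy)-7,9-dimethoxy-3-(propan-2-yloxy)dibenzo[b,d]furan-2-carbaldehyde, 22 1-iodo-3,5-dimethoxybenzene
Product: 23 1-[2-bromo-3-(3,5-dimethoxyphenoxy)-4-methoxy-6-(propan-2-yloxy)phenoxy]-6-(3,5-dimethoxyphenoxy)-7,9-dimethoxy-3-(propan-2-yloxy)dibenzo[b,d]furan-2-carbaldehyde
Conditions: CuI (20 mol%), picolinic acid (40 mol%), K3PO4, 22 (2 equiv), DMSO, 80 °C, argon
Reagents that add atoms: none
Why: Ullmann diaryl ether synthesis on a 2,6-disubstituted phenol; the unhindered aryl iodide should react well before the doubly flanked, electron-rich aryl bromide of 21, which is kept for step 15.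

Step 14
Reactants: 23 1-[2-bromo-3-(3,5-dimethoxyphenoxy)-4-methoxy-6-(propan-2-yloxy)phenoxy]-6-(3,5-dimethoxyphenoxy)-7,9-dimethoxy-3-(propan-2-yloxy)dibenzo[b,d]furan-2-carbaldehyde
Product: 25 1-[2-bromo-3-(3,5-dimethoxyphenoxy)-4-methoxy-6-(propan-2-yloxy)phenoxy]-6-(3,5-dimethoxyphenoxy)-7,9-dimethoxy-3-(propan-2-yloxy)dibenzo[b,d]furan-2-ol, via aryl formate 24 (not isolated)
Conditions: mCPBA, CH2Cl2, 0 °C to rt; then K2CO3 (0.2 equiv), MeOH, 0 °C, argon
Reagents that add atoms: mCPBA, O=C(OO)c1cccc(Cl)c1
Why: Baeyer–Villiger oxidation of a benzaldehyde with oxygen on both ortho carbons and on the para carbon (aryl migration), then formate methanolysis. Ring A is no longer a quinone, so the freed C2 phenoxide cannot shift the ring A ether.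

Step 15
Reactants: 25 1-[2-bromo-3-(3,5-dimethoxyphenoxy)-4-methoxy-6-(propan-2-yloxy)phenoxy]-6-(3,5-dimethoxyphenoxy)-7,9-dimethoxy-3-(propan-2-yloxy)dibenzo[b,d]furan-2-ol
Product: 26 phlorofucofuroeckol A heptamethyl diisopropyl ether (isopropyl on the ring B oxygen at C3 and on the ring A oxygen at A4, methyl on the other seven)
Conditions: CuI (20 mol%), N,N-dimethylglycine (40 mol%), Cs2CO3, dioxane, 100 °C, argon
Reagents that add atoms: none
Why: Intramolecular Ullmann etherification of a 2-(2-bromophenoxy)phenol, a standard closure of dibenzo-1,4-dioxins; only one six-membered ring can form, so the connectivity set in step 11 is kept.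

Step 16
Reactants: 26 phlorofucofuroeckol A heptamethyl diisopropyl ether
Product: 27 phlorofucofuroeckol A
Conditions: BBr3 (excess), CH2Cl2, −78 °C to rt; then MeOH, H2O; argon throughout
Reagents that add atoms: none
Why: BBr3 cleaves aryl methyl and aryl isopropyl ethers alike, while diaryl ether, furan and dioxin C–O bonds (both carbons sp2) are not attacked. The nonaphenol is worked up without base and under argon.

## Compound list

1 | 2-hydroxy-4,6-dimethoxybenzaldehyde | COc1cc(O)c(C=O)c(OC)c1 | starting material
2 | 2-(benzyloxy)-4,6-dimethoxybenzaldehyde | COc1cc(OCc2ccccc2)c(C=O)c(OC)c1 | intermediate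
3 | 2-(benzyloxy)-4,6-dimethoxyphenyl formate | COc1cc(OCc2ccccc2)c(OC=O)c(OC)c1 | intermediate
4 | 2-(benzyloxy)-4,6-dimethoxyphenol | COc1cc(OCc2ccccc2)c(O)c(OC)c1 | intermediate
5 | 1-bromo-3,5-dimethoxybenzene | COc1cc(Br)cc(OC)c1 | starting material
6 | 1-(benzyloxy)-2-(3,5-dimethoxyphenoxy)-3,5-dimethoxybenzene | COc1cc(OC)cc(Oc2c(OC)cc(OC)cc2OCc2ccccc2)c1 | intermediate
7 | 2-(3,5-dimethoxyphenoxy)-3,5-dimethoxyphenol | COc1cc(OC)cc(Oc2c(OC)cc(OC)cc2O)c1 | intermediate
8 | O-[2-(3,5-dimethoxyphenoxy)-3,5-dimethoxyphenyl]hydroxylamine | COc1cc(OC)cc(Oc2c(OC)cc(OC)cc2ON)c1 | intermediate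
9 | phloroglucinol (benzene-1,3,5-triol) | Oc1cc(O)cc(O)c1 | starting material
10 | 5-{[2-(3,5-dimethoxyphenoxy)-3,5-dimethoxyphenoxy]amino}benzene-1,3-diol | COc1cc(OC)cc(Oc2c(OC)cc(OC)cc2ONc2cc(O)cc(O)c2)c1 | intermediate
11 | 6-amino-3'-(3,5-dimethoxyphenoxy)-4',6'-dimethoxy-[1,1'-biphenyl]-2,2',4-triol | COc1cc(OC)cc(Oc2c(OC)cc(OC)c(-c3c(N)cc(O)cc3O)c2O)c1 | intermediate
12 | 6-(3,5-dimethoxyphenoxy)-7,9-dimethoxydibenzo[b,d]furan-1,3-diol | COc1cc(OC)cc(Oc2c(OC)cc(OC)c3c2oc2cc(O)cc(O)c23)c1 | intermediate
13 | 6-(3,5-dimethoxyphenoxy)-7,9-dimethoxy-3-(propan-2-yloxy)dibenzo[b,d]furan-1-ol | COc1cc(OC)cc(Oc2c(OC)cc(OC)c3c2oc2cc(OC(C)C)cc(O)c23)c1 | intermediate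
14 | 6-(3,5-dimethoxyphenoxy)-1-hydroxy-7,9-dimethoxy-3-(propan-2-yloxy)dibenzo[b,d]furan-2-carbaldehyde | COc1cc(OC)cc(Oc2c(OC)cc(OC)c3c2oc2cc(OC(C)C)c(C=O)c(O)c23)c1 | intermediate
15 | 3-bromo-4-hydroxy-5-methoxybenzaldehyde (5-bromovanillin) | COc1cc(C=O)cc(Br)c1O | starting material
16 | 2,3-dibromo-4-hydroxy-5-methoxybenzaldehyde | COc1cc(C=O)c(Br)c(Br)c1O | intermediate
17 | 2,3-dibromo-5-methoxybenzene-1,4-diol | COc1cc(O)c(Br)c(Br)c1O | intermediate
18 | 2,3-dibromo-5-methoxycyclohexa-2,5-diene-1,4-dione | COC1=CC(=O)C(Br)=C(Br)C1=O | intermediate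
19 | 1-[(2-bromo-4-methoxy-3,6-dioxocyclohexa-1,4-dien-1-yl)oxy]-6-(3,5-dimethoxyphenoxy)-7,9-dimethoxy-3-(propan-2-yloxy)dibenzo[b,d]furan-2-carbaldehyde | COc1cc(OC)cc(Oc2c(OC)cc(OC)c3c2oc2cc(OC(C)C)c(C=O)c(OC4=C(Br)C(=O)C(OC)=CC4=O)c23)c1 | intermediate
20 | 1-(2-bromo-3,6-dihydroxy-4-methoxyphenoxy)-6-(3,5-dimethoxyphenoxy)-7,9-dimethoxy-3-(propan-2-yloxy)dibenzo[b,d]furan-2-carbaldehyde | COc1cc(OC)cc(Oc2c(OC)cc(OC)c3c2oc2cc(OC(C)C)c(C=O)c(Oc4c(Br)c(O)c(OC)cc4O)c23)c1 | intermediate
21 | 1-[2-bromo-3-hydroxy-4-methoxy-6-(propan-2-yloxy)phenoxy]-6-(3,5-dimethoxyphenoxy)-7,9-dimethoxy-3-(propan-2-yloxy)dibenzo[b,d]furan-2-carbaldehyde | COc1cc(OC)cc(Oc2c(OC)cc(OC)c3c2oc2cc(OC(C)C)c(C=O)c(Oc4c(Br)c(O)c(OC)cc4OC(C)C)c23)c1 | intermediate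
22 | 1-iodo-3,5-dimethoxybenzene | COc1cc(I)cc(OC)c1 | starting material
23 | 1-[2-bromo-3-(3,5-dimethoxyphenoxy)-4-methoxy-6-(propan-2-yloxy)phenoxy]-6-(3,5-dimethoxyphenoxy)-7,9-dimethoxy-3-(propan-2-yloxy)dibenzo[b,d]furan-2-carbaldehyde | COc1cc(OC)cc(Oc2c(OC)cc(OC)c3c2oc2cc(OC(C)C)c(C=O)c(Oc4c(Br)c(Oc5cc(OC)cc(OC)c5)c(OC)cc4OC(C)C)c23)c1 | intermediate
24 | 1-[2-bromo-3-(3,5-dimethoxyphenoxy)-4-methoxy-6-(propan-2-yloxy)phenoxy]-6-(3,5-dimethoxyphenoxy)-7,9-dimethoxy-3-(propan-2-yloxy)dibenzo[b,d]furan-2-yl formate | COc1cc(OC)cc(Oc2c(OC)cc(OC)c3c2oc2cc(OC(C)C)c(OC=O)c(Oc4c(Br)c(Oc5cc(OC)cc(OC)c5)c(OC)cc4OC(C)C)c23)c1 | intermediate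
25 | 1-[2-bromo-3-(3,5-dimethoxyphenoxy)-4-methoxy-6-(propan-2-yloxy)phenoxy]-6-(3,5-dimethoxyphenoxy)-7,9-dimethoxy-3-(propan-2-yloxy)dibenzo[b,d]furan-2-ol | COc1cc(OC)cc(Oc2c(OC)cc(OC)c3c2oc2cc(OC(C)C)c(O)c(Oc4c(Br)c(Oc5cc(OC)cc(OC)c5)c(OC)cc4OC(C)C)c23)c1 | intermediate
26 | phlorofucofuroeckol A heptamethyl diisopropyl ether (isopropyl on the ring B oxygen at C3 and the ring A oxygen at A4) | COc1cc(OC)cc(Oc2c(OC)cc(OC(C)C)c3c2Oc2c(OC(C)C)cc4oc5c(Oc6cc(OC)cc(OC)c6)c(OC)cc(OC)c5c4c2O3)c1 | intermediate
27 | phlorofucofuroeckol A | Oc1cc(O)cc(Oc2c(O)cc(O)c3c2Oc2c(O)cc4oc5c(Oc6cc(O)cc(O)c6)c(O)cc(O)c5c4c2O3)c1 | target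

## Step count and least certain steps

Total: 16 steps. Longest linear sequence: 14 steps (steps 1–8 and 11–16, from 1 to 27); quinone 18 is made in the side branch of steps 9 and 10.

**Step 6 (key step).** The most likely failure is acid-induced heterolysis of the N–O bond of protonated 8 before it condenses, because phloroglucinol offers only a small equilibrium share of its keto form; this would return phenol 7 and aminate other nucleophiles in the flask. A second possibility is stalling at aminobiaryl 11 through slow loss of ammonia. The fallback uses known chemistry, sets out from 7 and comes back at 12: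
- Phenol 7 is coupled with commercial 1-bromo-3,5-bis(benzyloxy)benzene (CuI, picolinic acid, K3PO4, DMSO, 90 °C) to give 1-[3,5-bis(benzyloxy)phenoxy]-2-(3,5-dimethoxyphenoxy)-3,5-dimethoxybenzene F1.
- Oxidative double C–H coupling of the diaryl ether (Pd(OAc)2, pivalic acid, K2CO3, air, 120 °C) joins the only free ortho carbon of ring C to an ortho carbon of the new ring and gives 1,3-bis(benzyloxy)-6-(3,5-dimethoxyphenoxy)-7,9-dimethoxydibenzo[b,d]furan F2.
- Hydrogenolysis (H2, Pd/C) returns to 12.

**Step 5.** Electron transfer from the very electron-rich phenoxide to MSH and amination on ring carbon instead of oxygen may consume the phenol. The fallback builds the N–O–aryl unit from the other side; it sets out from 7 and comes back at 8: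
- Triflation (Tf2O, pyridine, CH2Cl2) gives 2-(3,5-dimethoxyphenoxy)-3,5-dimethoxyphenyl trifluoromethanesulfonate F3.
- Coupling with ethyl N-hydroxyethanimidate ([Pd(allyl)Cl]2, tBuBrettPhos, Cs2CO3, toluene, 65 °C) gives ethyl (1E)-N-[2-(3,5-dimethoxyphenoxy)-3,5-dimethoxyphenoxy]ethanimidate F4.
- Hydrolysis (HCl, dioxane/H2O, then NaHCO3) releases 8.

**Step 13.** Ligand exchange of the doubly ortho-substituted phenoxide at CuI may be slow, leaving time for insertion into the C–Br bond of a second molecule and for protodebromination. The fallback is a metal-free arylation; it sets out from 21 and comes back at 23: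
- Iodide 22 is converted in one pot (mCPBA, TsOH·H2O, then 1,3,5-trimethoxybenzene) into (3,5-dimethoxyphenyl)(2,4,6-trimethoxyphenyl)iodonium 4-methylbenzenesulfonate F5.
- The potassium phenoxide of 21 (KOtBu, THF, rt) takes the less electron-rich aryl group from F5 and gives 23, with the aryl bromide untouched.

**Step 15.** CuI may fail to insert into an aryl bromide that lies between two aryloxy groups on a pentaoxygenated ring, so that slow hydrodebromination takes the place of ring closure. The fallback makes both dioxin bonds on the quinone; it sets out from 13 and comes back at 26: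
- Ortho-oxygenation of 13 (2-iodoxybenzoic acid, DMF, rt; then Na2S2O4) gives 6-(3,5-dimethoxyphenoxy)-7,9-dimethoxy-3-(propan-2-yloxy)dibenzo[b,d]furan-1,2-diol F6.
- Double displacement on 18 (K2CO3, MeCN, 0 °C to rt) gives the dioxin-fused methoxyquinone F7.
- Na2S2O4 reduces F7 to the dioxin-fused hydroquinone F8.
- 2-Bromopropane and K2CO3 cap the less hindered A4 hydroxyl to give the mono-isopropyl ether F9.
- Arylation with 22 (CuI, picolinic acid, K3PO4, DMSO) gives 26.

This fallback is shorter but does not secure the sense of the annulation. The regioisomer with ring A turned round may form through attack by the other oxygen or through aryloxy migration on the quinone, so F7 would have to be separated and assigned by HMBC. That is why it is not the main line.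

## Further compounds

F1 | step 6 | 1-[3,5-bis(benzyloxy)phenoxy]-2-(3,5-dimethoxyphenoxy)-3,5-dimethoxybenzene | COc1cc(OC)cc(Oc2c(OC)cc(OC)cc2Oc2cc(OCc3ccccc3)cc(OCc3ccccc3)c2)c1
F2 | step 6 | 1,3-bis(benzyloxy)-6-(3,5-dimethoxyphenoxy)-7,9-dimethoxydibenzo[b,d]furan | COc1cc(OC)cc(Oc2c(OC)cc(OC)c3c2oc2cc(OCc4ccccc4)cc(OCc4ccccc4)c23)c1
F3 | step 5 | 2-(3,5-dimethoxyphenoxy)-3,5-dimethoxyphenyl trifluoromethanesulfonate | COc1cc(OC)cc(Oc2c(OC)cc(OC)cc2OS(=O)(=O)C(F)(F)F)c1
F4 | step 5 | ethyl (1E)-N-[2-(3,5-dimethoxyphenoxy)-3,5-dimethoxyphenoxy]ethanimidate | CCO/C(C)=N/Oc1cc(OC)cc(OC)c1Oc1cc(OC)cc(OC)c1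
F5 | step 13 | (3,5-dimethoxyphenyl)(2,4,6-trimethoxyphenyl)iodonium 4-methylbenzenesulfonate | COc1cc(OC)cc([I+]c2c(OC)cc(OC)cc2OC)c1.Cc1ccc(S(=O)(=O)[O-])cc1
F6 | step 15 | 6-(3,5-dimethoxyphenoxy)-7,9-dimethoxy-3-(propan-2-yloxy)dibenzo[b,d]furan-1,2-diol | COc1cc(OC)cc(Oc2c(OC)cc(OC)c3c2oc2cc(OC(C)C)c(O)c(O)c23)c1
F7 | step 15 | dioxin-fused methoxyquinone of the B–C–D unit (ring A as 1,4-quinone, methoxyl on A2) | COC1=CC(=O)C2=C(C1=O)Oc1c(OC(C)C)cc3oc4c(Oc5cc(OC)cc(OC)c5)c(OC)cc(OC)c4c3c1O2
F8 | step 15 | dioxin-fused hydroquinone (hydroxyls on A1 and A4, methoxyl on A2) | COc1cc(O)c2c(c1O)Oc1c(OC(C)C)cc3oc4c(Oc5cc(OC)cc(OC)c5)c(OC)cc(OC)c4c3c1O2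
F9 | step 15 | dioxin-fused phenol with isopropyl ether on A4 and free hydroxyl on A1 | COc1cc(OC(C)C)c2c(c1O)Oc1c(OC(C)C)cc3oc4c(Oc5cc(OC)cc(OC)c5)c(OC)cc(OC)c4c3c1O2
A1 | alternative 1 | 3,4-dihydroxy-5-methoxybenzaldehyde | COc1cc(C=O)cc(O)c1O
A2 | alternative 1 | 2,3-dichloro-5-methoxy-1,4-benzoquinone | COC1=CC(=O)C(Cl)=C(Cl)C1=O
A3 | alternative 1 | dioxin-fused methoxyquinone aldehyde | COC1=CC(=O)C2=C(Oc3c(OC)cc(C=O)cc3O2)C1=O
A4 | alternative 2 | racemic 2-(3,5-dimethoxyphenoxy)-4-(1-ethoxyethenyl)-3-(propan-2-yloxy)-4-[(triethylsilyl)oxy]cyclobut-2-en-1-one | C=C(OCC)C1(O[Si](CC)(CC)CC)C(OC(C)C)=C(Oc2cc(OC)cc(OC)c2)C1=O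
A5 | alternative 2 | ring E–A phenol with ethyl, triethylsilyl and isopropyl ethers | Oc1cc(OCC)c(O[Si](CC)(CC)CC)c(OC(C)C)c1Oc1cc(OC)cc(OC)c1
A6 | alternative 3 | core bis(ethynyl ether) (pentamethyl ether of the B–A–C core, ethynyloxy on C6 and on A1) | C#COc1c(OC)cc(OC)c2c1Oc1c(OC)cc3oc4c(OC#C)c(OC)cc(OC)c4c3c1O2
A7 | alternative 3 | 3-ethoxycyclobut-2-en-1-one | CCOC1=CC(=O)C1
A8 | alternative 3 | target skeleton as pentamethyl diethyl ether with two free phenols | CCOc1cc(O)cc(Oc2c(OC)cc(OC)c3c2Oc2c(OC)cc4oc5c(Oc6cc(O)cc(OCC)c6)c(OC)cc(OC)c5c4c2O3)c1
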